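**Strategy.** Everything rests on cutting ring B, the 2,3-dibromo-4,5-dihydroxyphenyl ring, across its C1'–C6' and C2'–C3' bonds. The C3'–C4'–C5'–C6' unit with both oxygens then comes from 2,3-bis(trimethylsilyloxy)butadiene, and the C1'–C2' pair with the C2' bromine from a bromoalkynyl ketone that already carries ring A. One thermal Diels–Alder reaction followed by desilylation closes ring B, delivers it directly at the catechol oxidation level, installs the C2' bromine and leaves the carbonyl that later becomes the CH2 bridge. The dienophile is an aryl 3-bromopropynyl ketone whose aryl group is the complete ring A: C3 bromine, C4 and C5 methoxy groups and a pivalate-protected hydroxyethyl chain at C1.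

Key step: step 9

Assumption: the target is made as the free hydrogen sulfate drawn. Ring A is numbered C1 (side chain), C2 (bridge carbon), C3 (Br), C4 and C5 (oxygens), C6 (H); ring B is numbered C1' (bridge), C2' and C3' (Br), C4' and C5' (OH), C6' (H). Compounds 5, 8, 9 and 17 are racemic; each of these centres is removed later and the target is achiral.

Step 1
Reactants: 1 homovanillyl alcohol, 2-(4-hydroxy-3-methoxyphenyl)ethanol
Product: 2 2-(3-bromo-4-hydroxy-5-methoxyphenyl)ethanol
Conditions: NBS (1.0 equiv), MeCN, 0 °C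
Reagents that add atoms: N-bromosuccinimide, O=C1CCC(=O)N1Br
Why: Electrophilic aromatic bromination; the free phenol is the strongest director and its para position is blocked by the side chain, so bromine should enter at its only open ortho carbon, as in the bromination of vanillin to 5-bromovanillin.

Step 2
Reactants: 2 2-(3-bromo-4-hydroxy-5-methoxyphenyl)ethanol
Product: 3 2-(3-bromo-4,5-dimethoxyphenyl)ethanol
Conditions: MeI, K2CO3, acetone, reflux
Reagents that add atoms: iodomethane, CI
Why: Williamson ether synthesis; K2CO3 deprotonates only the phenol, so methylation should be selective over the aliphatic alcohol.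

Step 3
Reactants: 3 2-(3-bromo-4,5-dimethoxyphenyl)ethanol
Product: 4 2-(3-bromo-4,5-dimethoxyphenyl)ethyl pivalate
Conditions: PivCl, Et3N, DMAP (cat.), CH2Cl2, 0 °C to rt
Reagents that add atoms: pivaloyl chloride, CC(C)(C)C(=O)Cl
Why: DMAP-catalysed acylation of the primary alcohol; the hindered pivalate is chosen because it should resist TiCl4, the Grignard reagent of step 5, TFA and cold BBr3.

Step 4
Reactants: 4 2-(3-bromo-4,5-dimethoxyphenyl)ethyl pivalate
Product: 6 2-(3-bromo-2-formyl-4,5-dimethoxyphenyl)ethyl pivalate, via chloro(methoxy)methyl arene 5 (not isolated)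
Conditions: Cl2CHOMe, TiCl4, CH2Cl2, −78 to 0 °C; then H2O
Reagents that add atoms: dichloromethyl methyl ether, COC(Cl)Cl; water, O
Why: Rieche formylation (electrophilic aromatic substitution); the C5 methoxy group, the only one able to lie in the ring plane, directs para to the carbon between the bromine and the side chain, the same kind of site that takes the second bromine of 5-bromovanillin, and aqueous work-up hydrolyses chloro ether 5 to the aldehyde.

Step 5
Reactants: 6 2-(3-bromo-2-formyl-4,5-dimethoxyphenyl)ethyl pivalate; 7 ethynylmagnesium bromide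
Product: 8 2-[3-bromo-2-(1-hydroxyprop-2-yn-1-yl)-4,5-dimethoxyphenyl]ethyl pivalate (racemic)
Conditions: THF, −20 to 0 °C; then aq. NH4Cl
Reagents that add atoms: none
Why: 1,2-Addition of an alkynyl Grignard reagent to the aldehyde, which is far more electrophilic than the hindered pivalate, while the aryl bromide is inert; the carbinol centre forms racemic and is removed in step 7.

Step 6
Reactants: 8 2-[3-bromo-2-(1-hydroxyprop-2-yn-1-yl)-4,5-dimethoxyphenyl]ethyl pivalate
Product: 9 2-[3-bromo-2-(3-bromo-1-hydroxyprop-2-yn-1-yl)-4,5-dimethoxyphenyl]ethyl pivalate (racemic)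
Conditions: NBS, AgNO3 (10 mol%), acetone, rt, dark
Reagents that add atoms: N-bromosuccinimide, O=C1CCC(=O)N1Br
Why: Silver-catalysed electrophilic bromination of a terminal alkyne through its silver acetylide; it is placed before the oxidation so that no terminal ynone has to be handled.

Step 7
Reactants: 9 2-[3-bromo-2-(3-bromo-1-hydroxyprop-2-yn-1-yl)-4,5-dimethoxyphenyl]ethyl pivalate
Product: 10 2-[3-bromo-2-(3-bromoprop-2-ynoyl)-4,5-dimethoxyphenyl]ethyl pivalate
Conditions: Dess–Martin periodinane, CH2Cl2, 0 °C to rt
Reagents that add atoms: none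
Why: Dess–Martin oxidation of a secondary propargylic alcohol under neutral, non-nucleophilic conditions that should leave the electrophilic bromoalkyne intact; the carbinol stereocentre disappears.

Step 8
Reactants: 11 biacetyl, butane-2,3-dione
Product: 12 2,3-bis(trimethylsilyloxy)buta-1,3-diene
Conditions: TMSOTf (2.2 equiv), Et3N, Et2O, 0 °C to rt; distillation
Reagents that add atoms: trimethylsilyl trifluoromethanesulfonate, C[Si](C)(C)OS(=O)(=O)C(F)(F)F
Why: Double O-silylation of the twice enolizable 1,2-diketone by soft enolization, an established way to this bis(silyl enol ether) diene.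

Step 9
Reactants: 10 2-[3-bromo-2-(3-bromoprop-2-ynoyl)-4,5-dimethoxyphenyl]ethyl pivalate; 12 2,3-bis(trimethylsilyloxy)buta-1,3-diene
Product: 15 2-[3-bromo-2-(2-bromo-4,5-dihydroxybenzoyl)-4,5-dimethoxyphenyl]ethyl pivalate, via silyloxy cycloadduct 13 (not isolated), via cyclohexenedione 14 (not isolated)
Conditions: 12 (2.5 equiv), toluene, 90 °C, Ar; then 1 M HCl, THF, rt
Reagents that add atoms: none
Why: A concerted thermal [4+2] cycloaddition of normal electron demand joins the termini of the electron-rich s-cis diene to both carbons of the carbonyl-activated alkyne (C6' to C1', C3' to C2') and gives the 1,4-cyclohexadiene 13. The closest known reaction type is the Diels–Alder reaction of 2,3-bis(trimethylsilyloxy)butadiene with acetylenic ketones and esters, which gives catechols after desilylation, together with the use of 1-haloalkynyl carbonyl compounds as dienophiles. Ring B is closed as a six-membered carbocycle by intermolecular [4+2] annulation, both new bonds forming in the one pericyclic event. Aqueous acid cleaves both silyl enol ethers to the cyclohex-4-ene-1,2-dione 14, an isomer of the catechol that aromatizes by two enolizations, so no oxidant is needed and no stereocentre is created. The step needs only chemoselectivity: the diene is symmetric, so both orientations give the same product, the ynone is the only competent dienophile in 10, and metal-free neutral heating should leave the alkynyl and aryl C–Br bonds, the pivalate and the methyl ethers untouched.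

Step 10
Reactants: 15 2-[3-bromo-2-(2-bromo-4,5-dihydroxybenzoyl)-4,5-dimethoxyphenyl]ethyl pivalate
Product: 16 2-[3-bromo-2-(2,3-dibromo-4,5-dihydroxybenzoyl)-4,5-dimethoxyphenyl]ethyl pivalate
Conditions: Br2 (1.0 equiv), AcOH, 15 °C
Reagents that add atoms: bromine, BrBr
Why: Electrophilic aromatic bromination of the catechol; attack at C3' is ortho to the C4' hydroxyl and meta to the carbonyl, whereas attack at C6' would put positive charge on the acyl-bearing C1', and ring A should not compete because its one open carbon is only ortho to a methoxy group that is conjugated with the ketone.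

Step 11
Reactants: 16 2-[3-bromo-2-(2,3-dibromo-4,5-dihydroxybenzoyl)-4,5-dimethoxyphenyl]ethyl pivalate
Product: 18 2-[3-bromo-2-(2,3-dibromo-4,5-dihydroxybenzyl)-4,5-dimethoxyphenyl]ethyl pivalate, via diaryl carbinol 17 (not isolated)
Conditions: Et3SiH (4 equiv), TFA, CH2Cl2, rt to 45 °C
Reagents that add atoms: none
Why: Ionic hydrogenation of a diaryl ketone; protonation and hydride transfer give carbinol 17, which ionizes to a benzhydryl cation stabilized by the para C4' hydroxyl and the para C5 methoxy group and is reduced again, while the pivalate keeps the side-chain oxygen from trapping the cation as an isochroman.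

Step 12
Reactants: 18 2-[3-bromo-2-(2,3-dibromo-4,5-dihydroxybenzyl)-4,5-dimethoxyphenyl]ethyl pivalate
Product: 19 2-[3-bromo-2-(2,3-dibromo-4,5-dihydroxybenzyl)-4,5-dihydroxyphenyl]ethyl pivalate
Conditions: BBr3 (8 equiv), CH2Cl2, −78 to 0 °C; then ice-water
Reagents that add atoms: none
Why: Lewis acid cleavage of aryl methyl ethers; BBr3 coordinates each ether oxygen and bromide removes the methyl group by SN2, whereas the primary pivalate should be cleaved much more slowly at or below 0 °C.

Step 13
Reactants: 19 2-[3-bromo-2-(2,3-dibromo-4,5-dihydroxybenzyl)-4,5-dihydroxyphenyl]ethyl pivalate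
Product: 20 3-bromo-4-(2,3-dibromo-4,5-dihydroxybenzyl)-5-(2-hydroxyethyl)benzene-1,2-diol
Conditions: iBu2AlH (8 equiv), THF, −78 to 0 °C; then 1 M HCl
Reagents that add atoms: none
Why: Hydride reduction of the ester; the four phenols are first converted into aluminium phenoxides, which also shields the catechols from air oxidation, and the pivalate is then cleaved reductively under non-basic conditions to the primary alcohol.

Step 14
Reactants: 20 3-bromo-4-(2,3-dibromo-4,5-dihydroxybenzyl)-5-(2-hydroxyethyl)benzene-1,2-diol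
Product: 21 2-[3-bromo-2-(2,3-dibromo-4,5-dihydroxybenzyl)-4,5-dihydroxyphenyl]ethyl hydrogen sulfate
Conditions: SO3·pyridine (1.1 equiv), DMF, 0 °C to rt, Ar; then H2O, Dowex 50W (H+ form)
Reagents that add atoms: sulfur trioxide pyridine complex, O=S(=O)([O-])[n+]1ccccc1
Why: O-Sulfation with a sulfur trioxide amine complex; without added base the unhindered primary alcohol should be far more nucleophilic than the hydrogen-bonded, bromine-flanked catechol hydroxyls, the weakly basic pyridine released should not form phenoxides, and acidic ion exchange gives the free hydrogen sulfate.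

**Compound list**

1 | homovanillyl alcohol, 2-(4-hydroxy-3-methoxyphenyl)ethanol | COc1cc(CCO)ccc1O | starting material
2 | 2-(3-bromo-4-hydroxy-5-methoxyphenyl)ethanol | COc1cc(CCO)cc(Br)c1O | intermediate
3 | 2-(3-bromo-4,5-dimethoxyphenyl)ethanol | COc1cc(CCO)cc(Br)c1OC | intermediate
4 | 2-(3-bromo-4,5-dimethoxyphenyl)ethyl pivalate | CC(C)(C)C(=O)OCCc1cc(OC)c(OC)c(Br)c1 | intermediate
5 | 2-{3-bromo-2-[chloro(methoxy)methyl]-4,5-dimethoxyphenyl}ethyl pivalate (racemic) | CC(C)(C)C(=O)OCCc1cc(OC)c(OC)c(Br)c1C(Cl)OC | intermediate (not isolated)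
6 | 2-(3-bromo-2-formyl-4,5-dimethoxyphenyl)ethyl pivalate | CC(C)(C)C(=O)OCCc1cc(OC)c(OC)c(Br)c1C=O | intermediate
7 | ethynylmagnesium bromide | C#C[Mg]Br | starting material
8 | 2-[3-bromo-2-(1-hydroxyprop-2-yn-1-yl)-4,5-dimethoxyphenyl]ethyl pivalate (racemic) | CC(C)(C)C(=O)OCCc1cc(OC)c(OC)c(Br)c1C(O)C#C | intermediate
9 | 2-[3-bromo-2-(3-bromo-1-hydroxyprop-2-yn-1-yl)-4,5-dimethoxyphenyl]ethyl pivalate (racemic) | CC(C)(C)C(=O)OCCc1cc(OC)c(OC)c(Br)c1C(O)C#CBr | intermediate
10 | 2-[3-bromo-2-(3-bromoprop-2-ynoyl)-4,5-dimethoxyphenyl]ethyl pivalate | CC(C)(C)C(=O)OCCc1cc(OC)c(OC)c(Br)c1C(=O)C#CBr | intermediate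
11 | biacetyl, butane-2,3-dione | CC(=O)C(C)=O | starting material
12 | 2,3-bis(trimethylsilyloxy)buta-1,3-diene | C=C(O[Si](C)(C)C)C(=C)O[Si](C)(C)C | intermediate
13 | 2-{3-bromo-2-[2-bromo-4,5-bis(trimethylsilyloxy)cyclohexa-1,4-diene-1-carbonyl]-4,5-dimethoxyphenyl}ethyl pivalate | CC(C)(C)C(=O)OCCc1cc(OC)c(OC)c(Br)c1C(=O)C1=C(Br)CC(O[Si](C)(C)C)=C(O[Si](C)(C)C)C1 | intermediate (not isolated)
14 | 2-[3-bromo-2-(2-bromo-4,5-dioxocyclohex-1-ene-1-carbonyl)-4,5-dimethoxyphenyl]ethyl pivalate | CC(C)(C)C(=O)OCCc1cc(OC)c(OC)c(Br)c1C(=O)C1=C(Br)CC(=O)C(=O)C1 | intermediate (not isolated)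
15 | 2-[3-bromo-2-(2-bromo-4,5-dihydroxybenzoyl)-4,5-dimethoxyphenyl]ethyl pivalate | CC(C)(C)C(=O)OCCc1cc(OC)c(OC)c(Br)c1C(=O)c1cc(O)c(O)cc1Br | intermediate
16 | 2-[3-bromo-2-(2,3-dibromo-4,5-dihydroxybenzoyl)-4,5-dimethoxyphenyl]ethyl pivalate | CC(C)(C)C(=O)OCCc1cc(OC)c(OC)c(Br)c1C(=O)c1cc(O)c(O)c(Br)c1Br | intermediate
17 | 2-{3-bromo-2-[(2,3-dibromo-4,5-dihydroxyphenyl)(hydroxy)methyl]-4,5-dimethoxyphenyl}ethyl pivalate (racemic) | CC(C)(C)C(=O)OCCc1cc(OC)c(OC)c(Br)c1C(O)c1cc(O)c(O)c(Br)c1Br | intermediate (not isolated)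
18 | 2-[3-bromo-2-(2,3-dibromo-4,5-dihydroxybenzyl)-4,5-dimethoxyphenyl]ethyl pivalate | CC(C)(C)C(=O)OCCc1cc(OC)c(OC)c(Br)c1Cc1cc(O)c(O)c(Br)c1Br | intermediate
19 | 2-[3-bromo-2-(2,3-dibromo-4,5-dihydroxybenzyl)-4,5-dihydroxyphenyl]ethyl pivalate | CC(C)(C)C(=O)OCCc1cc(O)c(O)c(Br)c1Cc1cc(O)c(O)c(Br)c1Br | intermediate
20 | 3-bromo-4-(2,3-dibromo-4,5-dihydroxybenzyl)-5-(2-hydroxyethyl)benzene-1,2-diol | OCCc1cc(O)c(O)c(Br)c1Cc1cc(O)c(O)c(Br)c1Br | intermediate
21 | 2-[3-bromo-2-(2,3-dibromo-4,5-dihydroxybenzyl)-4,5-dihydroxyphenyl]ethyl hydrogen sulfate | O=S(=O)(O)OCCc1cc(O)c(O)c(Br)c1Cc1cc(O)c(O)c(Br)c1Br | target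

**Step count.** Total: 14 steps. Longest linear sequence: 13 steps (steps 1–7 and 9–14, from homovanillyl alcohol); step 8 is a one-step side branch.

**Steps most likely to fail**

Step 9. The hindered bromoynone may decompose, or lose its alkynyl bromine by addition–elimination, faster than it undergoes cycloaddition, or the silyl enol ethers of the diene may be hydrolysed before the cycloaddition is complete. The fallback introduces the C2' bromine after ring formation instead of through the dienophile. Setting out from propargylic alcohol 8, Dess–Martin oxidation should give the terminal ynone 2-(3-bromo-4,5-dimethoxy-2-propynoylphenyl)ethyl pivalate F1. This less hindered dienophile is heated with diene 12 in toluene and the crude product is treated with dilute HCl. That should lead through the bis(silyloxy)cyclohexadiene cycloadduct F2 and the cyclohexenedione F3, neither isolated, to 2-[3-bromo-2-(3,4-dihydroxybenzoyl)-4,5-dimethoxyphenyl]ethyl pivalate F4. Bromination with two equivalents of Br2 in AcOH, first ortho to the C4' hydroxyl (C3') and then para to the C5' hydroxyl (C2'), comes back to the route at compound 16.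

Step 4. Attack of the bulky titanium-bound electrophile at the carbon flanked by the bromine and the side chain may be slow, so that formylation drifts to the other open ring carbon or TiCl4 begins to cleave the methyl ethers. The fallback replaces direct formylation by halogenation and metalation. Setting out from pivalate 4, iodination with NIS and catalytic TFA in MeCN, para to the C5 methoxy group, should give 2-(3-bromo-2-iodo-4,5-dimethoxyphenyl)ethyl pivalate F5. Iodine–magnesium exchange with iPrMgCl·LiCl in THF at −40 °C is selective for iodine over bromine and tolerated by the pivalate, and should give the arylmagnesium chloride F6 (not isolated). Quenching with DMF and work-up with dilute HCl comes back to the route at aldehyde 6.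

Step 14. Sulfation may spill over to the acidic catechol hydroxyls and give mixtures of regioisomeric and multiple sulfates. The fallback masks both catechols as cyclic boronates before sulfation. Setting out from pentaol 20, condensation with PhB(OH)2 (2 equiv) in toluene/THF with azeotropic removal of water should give the bis(2-phenyl-1,3,2-benzodioxaborole) F7, in which only the primary alcohol is free. SO3·pyridine in dry DMF should then give the boronate-protected hydrogen sulfate F8. Aqueous work-up and acidic ion exchange hydrolyse both boronates and come back to the route at target 21.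

**Further compounds**

F1 | step 9 | 2-(3-bromo-4,5-dimethoxy-2-propynoylphenyl)ethyl pivalate | CC(C)(C)C(=O)OCCc1cc(OC)c(OC)c(Br)c1C(=O)C#C
F2 | step 9 | 2-{2-[4,5-bis(trimethylsilyloxy)cyclohexa-1,4-diene-1-carbonyl]-3-bromo-4,5-dimethoxyphenyl}ethyl pivalate | CC(C)(C)C(=O)OCCc1cc(OC)c(OC)c(Br)c1C(=O)C1=CCC(O[Si](C)(C)C)=C(O[Si](C)(C)C)C1
F3 | step 9 | 2-[3-bromo-2-(4,5-dioxocyclohex-1-ene-1-carbonyl)-4,5-dimethoxyphenyl]ethyl pivalate | CC(C)(C)C(=O)OCCc1cc(OC)c(OC)c(Br)c1C(=O)C1=CCC(=O)C(=O)C1
F4 | step 9 | 2-[3-bromo-2-(3,4-dihydroxybenzoyl)-4,5-dimethoxyphenyl]ethyl pivalate | CC(C)(C)C(=O)OCCc1cc(OC)c(OC)c(Br)c1C(=O)c1ccc(O)c(O)c1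
F5 | step 4 | 2-(3-bromo-2-iodo-4,5-dimethoxyphenyl)ethyl pivalate | CC(C)(C)C(=O)OCCc1cc(OC)c(OC)c(Br)c1I
F6 | step 4 | {2-bromo-3,4-dimethoxy-6-[2-(pivaloyloxy)ethyl]phenyl}magnesium chloride | CC(C)(C)C(=O)OCCc1cc(OC)c(OC)c(Br)c1[Mg]Cl
F7 | step 14 | 2-{7-bromo-6-[(6,7-dibromo-2-phenyl-1,3,2-benzodioxaborol-5-yl)methyl]-2-phenyl-1,3,2-benzodioxaborol-5-yl}ethanol | OCCc1cc2OB(c3ccccc3)Oc2c(Br)c1Cc1cc2OB(c3ccccc3)Oc2c(Br)c1Br
F8 | step 14 | 2-{7-bromo-6-[(6,7-dibromo-2-phenyl-1,3,2-benzodioxaborol-5-yl)methyl]-2-phenyl-1,3,2-benzodioxaborol-5-yl}ethyl hydrogen sulfate | O=S(=O)(O)OCCc1cc2OB(c3ccccc3)Oc2c(Br)c1Cc1cc2OB(c3ccccc3)Oc2c(Br)c1Br
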